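**Retrosynthetic overview**
- The target is cut between the syringyl ring and C1: an aryl bromide plus a ketone homoenolate (carbanion β to the C3 ketone). The homoenolate is stored as a 1-substituted cyclopropanol and released by Pd-catalysed ring opening.
- The cyclopropanol comes from methyl (R)-3-hydroxy-5-arylpentanoate by a Kulinkovich reaction; the carbinol stereocentre is already in place.
- The (R)-β-hydroxy ester comes from the β-keto ester by Noyori hydrogenation (sets the only stereocentre); the β-keto ester comes from zingerone and dimethyl carbonate.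
- Rings: both arenes are bought. The only ring made is the cyclopropane (step 3), which is opened again in step 4. No protecting groups are used.

Assumption: the target is the (5R) enantiomer, as read from the SMILES; zingerone and 4-bromo-2,6-dimethoxyphenol are taken as catalogue chemicals.

**Step 1**
Reactants: 1 zingerone [4-(4-hydroxy-3-methoxyphenyl)butan-2-one]
Product: 2 methyl 5-(4-hydroxy-3-methoxyphenyl)-3-oxopentanoate
Conditions: NaH (3.5 equiv), (MeO)2CO (5 equiv), THF, reflux; then 1 M HCl, 0 °C
Reagents that add atoms: dimethyl carbonate, COC(=O)OC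
Why: Crossed Claisen condensation (C-methoxycarbonylation) at the less hindered methyl side of the ketone, driven by deprotonation of the β-keto ester product; the sodium phenoxide is a spectator because any aryl methyl carbonate is cleaved back by the methoxide released.

**Step 2**
Reactants: 2 methyl 5-(4-hydroxy-3-methoxyphenyl)-3-oxopentanoate
Product: 3 methyl (3R)-3-hydroxy-5-(4-hydroxy-3-methoxyphenyl)pentanoate
Conditions: RuCl2[(R)-BINAP] (0.5 mol %), H2 (50 bar), degassed MeOH, 50 °C
Reagents that add atoms: none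
Why: Noyori asymmetric hydrogenation of a β-keto ester; the ester-chelated ketone is reduced from one face under (R)-BINAP control to the (3R)-alcohol (same sense as methyl acetoacetate to methyl (R)-3-hydroxybutanoate, typically ≥97% ee), and the phenol and arene are untouched.

**Step 3**
Reactants: 3 methyl (3R)-3-hydroxy-5-(4-hydroxy-3-methoxyphenyl)pentanoate
Product: 4 1-[(2R)-2-hydroxy-4-(4-hydroxy-3-methoxyphenyl)butyl]cyclopropan-1-ol
Conditions: Ti(OiPr)4 (0.3 equiv), EtMgBr (5 equiv, slow addition), THF, 0 °C to rt; then sat. aq NH4Cl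
Reagents that add atoms: ethylmagnesium bromide, CC[Mg]Br
Why: Kulinkovich cyclopropanation, in which the titanacyclopropane from EtMgBr and Ti(OiPr)4 adds twice to the ester carbonyl as a 1,2-dicarbanion; the phenoxide and secondary alkoxide only consume two extra equivalents of Grignard reagent and the stereocentre is not involved.

**Step 4**
Reactants: 4 1-[(2R)-2-hydroxy-4-(4-hydroxy-3-methoxyphenyl)butyl]cyclopropan-1-ol; 5 4-bromo-2,6-dimethoxyphenol (1.3 equiv)
Product: 6 (5R)-5-hydroxy-7-(4-hydroxy-3-methoxyphenyl)-1-(4-hydroxy-3,5-dimethoxyphenyl)heptan-3-one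
Conditions: Pd(OAc)2 (5 mol %), XPhos (10 mol %), Cs2CO3 (3.5 equiv), degassed 1,4-dioxane, 60 °C; then aq NH4Cl
Reagents that add atoms: none
Why: Pd-catalysed ring-opening cross-coupling of a cyclopropanol with an aryl bromide (ketone homoenolate arylation, a known reaction type but untested with two free phenols): oxidative addition of 5, Pd-alkoxide formation at the strained tertiary alcohol, β-carbon elimination to the β-palladated ketone and XPhos-promoted C(sp3)–C(sp2) reductive elimination ahead of β-hydride elimination join the aryl carbon to the ketone β-carbon, while the remote C5 stereocentre is untouched.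

**Compound list**
1 | zingerone, 4-(4-hydroxy-3-methoxyphenyl)butan-2-one | CC(=O)CCc1ccc(O)c(OC)c1 | starting material
2 | methyl 5-(4-hydroxy-3-methoxyphenyl)-3-oxopentanoate | COC(=O)CC(=O)CCc1ccc(O)c(OC)c1 | intermediate
3 | methyl (3R)-3-hydroxy-5-(4-hydroxy-3-methoxyphenyl)pentanoate | COc1cc(CC[C@@H](O)CC(=O)OC)ccc1O | intermediate
4 | 1-[(2R)-2-hydroxy-4-(4-hydroxy-3-methoxyphenyl)butyl]cyclopropan-1-ol | COc1cc(CC[C@@H](O)CC2(O)CC2)ccc1O | intermediate
5 | 4-bromo-2,6-dimethoxyphenol | COc1cc(Br)cc(OC)c1O | starting material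
6 | (5R)-5-hydroxy-7-(4-hydroxy-3-methoxyphenyl)-1-(4-hydroxy-3,5-dimethoxyphenyl)heptan-3-one | COc1cc(CC[C@@H](O)CC(=O)CCc2cc(OC)c(O)c(OC)c2)ccc1O | target

**Totals**
Total step count: 4. Longest linear sequence: 4 steps (1 → 2 → 3 → 4 → 6); 5 is bought.

**Three steps most likely to fail**

Step 4 (most risky). The two caesium phenoxides may hold Pd as aryloxide complexes or make the salts insoluble. The β-palladated ketone may undergo β-hydride elimination to the vinyl ketone. The β-hydroxy ketone product may dehydrate or undergo retro-aldol on carbonate at 60 °C, which would also erode the stereocentre. The fallback sets out from 4 and 5 and comes back at 6, with the phenols masked as benzyl ethers so that the coupling runs on neutral partners with little base. 5 is benzylated (BnBr, K2CO3, DMF, rt) to 2-(benzyloxy)-5-bromo-1,3-dimethoxybenzene F1. Only the phenol of 4 is benzylated (BnBr 1.05 equiv, K2CO3, acetone, rt; the aliphatic hydroxyls are not alkylated) to 1-[(2R)-4-[4-(benzyloxy)-3-methoxyphenyl]-2-hydroxybutyl]cyclopropan-1-ol F2. F1 and F2 are coupled with Pd(OAc)2/XPhos and only 1.5 equiv Cs2CO3 in toluene at 60 °C to (5R)-1-[4-(benzyloxy)-3,5-dimethoxyphenyl]-7-[4-(benzyloxy)-3-methoxyphenyl]-5-hydroxyheptan-3-one F3. H2 (1 atm), Pd/C, EtOAc, rt then removes both benzyl groups and gives 6.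

Step 3. The magnesium phenoxide and β-alkoxide may tie up the titanium or precipitate, giving low conversion or simple ethyl addition to the ester. The fallback sets out from 3 and comes back at 4, with both hydroxyls silylated. 3 is treated with TBSCl (2.5 equiv), imidazole, DMF to give methyl (3R)-3-[(tert-butyldimethylsilyl)oxy]-5-[4-[(tert-butyldimethylsilyl)oxy]-3-methoxyphenyl]pentanoate F4. This undergoes the Kulinkovich reaction with 2.5 equiv EtMgBr and 15 mol % Ti(OiPr)4 in THF to 1-[(2R)-2-[(tert-butyldimethylsilyl)oxy]-4-[4-[(tert-butyldimethylsilyl)oxy]-3-methoxyphenyl]butyl]cyclopropan-1-ol F5. HF·pyridine in THF/pyridine, 0 °C to rt, removes both silyl groups and returns 4.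

Step 1. The phenoxide/enolate disodium salt may be too insoluble to acylate cleanly, or part of the material may be isolated as the aryl carbonate. The fallback sets out from 1 and comes back at 2, with the phenol benzylated first. 1 is benzylated (BnBr, K2CO3, acetone, reflux) to 4-[4-(benzyloxy)-3-methoxyphenyl]butan-2-one F6. This is methoxycarbonylated (NaH 2.5 equiv, dimethyl carbonate, THF, reflux), the well-behaved case for 4-arylbutan-2-ones, to methyl 5-[4-(benzyloxy)-3-methoxyphenyl]-3-oxopentanoate F7. Hydrogenolysis (H2 1 atm, Pd/C, EtOAc, rt) leaves the ketone alone and gives 2.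

**Further compounds**
F1 | step 4 | 2-(benzyloxy)-5-bromo-1,3-dimethoxybenzene | COc1cc(Br)cc(OC)c1OCc1ccccc1
F2 | step 4 | 1-[(2R)-4-[4-(benzyloxy)-3-methoxyphenyl]-2-hydroxybutyl]cyclopropan-1-ol | COc1cc(CC[C@@H](O)CC2(O)CC2)ccc1OCc1ccccc1
F3 | step 4 | (5R)-1-[4-(benzyloxy)-3,5-dimethoxyphenyl]-7-[4-(benzyloxy)-3-methoxyphenyl]-5-hydroxyheptan-3-one | COc1cc(CC[C@@H](O)CC(=O)CCc2cc(OC)c(OCc3ccccc3)c(OC)c2)ccc1OCc1ccccc1
F4 | step 3 | methyl (3R)-3-[(tert-butyldimethylsilyl)oxy]-5-[4-[(tert-butyldimethylsilyl)oxy]-3-methoxyphenyl]pentanoate | COc1cc(CC[C@@H](O[Si](C)(C)C(C)(C)C)CC(=O)OC)ccc1O[Si](C)(C)C(C)(C)C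
F5 | step 3 | 1-[(2R)-2-[(tert-butyldimethylsilyl)oxy]-4-[4-[(tert-butyldimethylsilyl)oxy]-3-methoxyphenyl]butyl]cyclopropan-1-ol | COc1cc(CC[C@@H](O[Si](C)(C)C(C)(C)C)CC2(O)CC2)ccc1O[Si](C)(C)C(C)(C)C
F6 | step 1 | 4-[4-(benzyloxy)-3-methoxyphenyl]butan-2-one | CC(=O)CCc1ccc(OCc2ccccc2)c(OC)c1
F7 | step 1 | methyl 5-[4-(benzyloxy)-3-methoxyphenyl]-3-oxopentanoate | COC(=O)CC(=O)CCc1ccc(OCc2ccccc2)c(OC)c1
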